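## Analysis of the target

Renealtin A (23) is a linear diarylheptanoid whose chain is numbered here from C1 (the ketone carbon) to C7 (the benzylic CH2), each end carrying a 4-hydroxy-3-methoxyphenyl ring. An ether oxygen links C3 and C6, so O, C3, C4, C5 and C6 form a 2,3,5-trisubstituted oxolane: C3 bears the CH2–C(=O)–aryl arm, C5 a free hydroxyl and C6 the arylmethyl arm. The stereocentres are 3R, 5R and 6R (2R, 4R, 5R in oxolane numbering) and all three substituents lie on one face of the ring; C5 and C6 are adjacent, C3 is separated from them by the C4 methylene. The sensitive groups are the two phenols, the secondary alcohol and above all the β-alkoxy aryl ketone: the ring oxygen on C3 can leave by retro-oxa-Michael elimination under base or strong acid, which would open the ring and scramble C3. The difficulties are the crowded all-cis ring, a centre (C3) that is only 1,3-related to the C5/C6 pair, and two almost identical aryl termini at different oxidation levels (ketone at C1, methylene at C7). The strategy rests on one feature: C1 is an aryl ketone carbon separated only by C2 from the oxygen-bearing C3, so C1 can be brought in as an aryl acyl anion that opens a C2–C3 oxirane, and the alkoxide this releases on C3 sits five atoms from C6, where a leaving group lets it close the ring. The C5/C6 oxygen pattern with C4 as a methylene is that of C3/C4 of 2-deoxy-L-ribose (1), provided C6 is inverted during ring closure.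

## Retrosynthetic reasoning

**23 back to 21.** Only O–H and C=O bonds are made at the end. The three hydroxyls of 23 are carried as benzyl ethers in 22, and the C1 carbonyl of 22 as the cyclic dithioketal in 21. This keeps the fragile β-alkoxy ketone masked until only near-neutral operations remain and frees all three hydroxyls in one hydrogenolysis. Forward, the thioketal must be hydrolysed without acid or base strong enough to open the ring, and the benzyl groups removed without reducing the aryl ketone.

**21 back to 19 and 14.** Two bonds of 21 are cut, C1–C2 and O–C6. C1–C2 is chosen because C1, as a dithiane carbon (19, from 18), is the one chain position that can be made nucleophilic without touching a stereocentre, and C2 is a methylene that can be the unsubstituted carbon of an oxirane. O–C6 is cut rather than O–C3 because opening the oxirane necessarily places the negative charge on the C3 oxygen; C6 must then be the electrophile, a sulfonate of configuration opposite to the product. The gain is fragment union and ring closure in one flask, both aryl groups at their final oxidation levels, and all stereochemical information on one partner, 14. Forward, 19 must attack the oxirane terminus of 14 faster than it touches the secondary tosylate, and alkoxide 20 must close the five-membered ring with clean inversion.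

**14 back to 12.** The C2–C3 oxirane of 14 comes from the terminal alkene of 12 through the epimer mixture 13; C–O bonds are cut, no C–C bond. The C3 oxygen is 1,3-anti to the C5 oxygen, a relationship that substrate-directed oxidations through a C5 oxygen do not favour, and the C5 oxygen is an ether anyway. Unselective peracid epoxidation followed by a catalyst-controlled hydrolytic resolution is therefore used. The price is half the material at this stage; the gain is a C3 configuration that does not depend on the substrate.

**12 back to 7 and 9.** The bond between C7 and its aryl ring is cut, giving the aryl nucleophile 10 (from bromide 9) and the C6–C7 oxirane 7. The cut is placed here and not at C6–C7 because C7 is then an unsubstituted oxirane carbon: regiochemistry is secure, and C6 keeps its oxygen and configuration. The hydroxyl released on C6 in 11 is exactly the one to be sulfonylated in 12.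

**7 back to 1.** Oxirane 7 holds the C5/C6 pair, C4 as a methylene and an allyl terminus, which is 2-deoxy-L-ribose 1 after one-carbon olefination to triol 2. Sugar C1 becomes C3, the new methylene is C2, and sugar C2 to C5 become C4 to C7. The three hydroxyls of 2 are told apart through the terminal acetonide 3, which leaves only the C5 hydroxyl free for benzylation to 4. Release of diol 5 and closure through the primary sulfonate 6 gives 7. Benzylating before the oxirane exists avoids an epoxy alkoxide that could undergo Payne rearrangement.

**18 back to 15 and 17; 9 back to 8.** Dithiane 18 is the thioacetal of benzyl-protected vanillin 16 (from 15) with dithiol 17, and 9 is the benzyl ether of bromophenol 8. Benzyl is used on all three oxygens so that one final step removes them.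

## Alternatives that were turned down

**Alternative 1:** The disconnection cuts C2–C3 and C6–C7 together, with C1 temporarily bonded to both C2 and C7, so the oxolane appears as the oxygen-bridged ring of a bicyclic ketone. In the forward key step Zn–Cu couple debrominates 1,1,3,3-tetrabromoacetone A3 to an oxyallyl cation, which furan A2 captures across its 2- and 5-positions in a (4+3) cycloaddition; the two bromines left over are then removed reductively, giving meso 8-oxabicyclo[3.2.1]oct-6-en-3-one A1. In its favour, A2 and A3 are very cheap, the cycloaddition is scalable and the C4=C5 alkene of A1 is a handle for the C5 oxygen. The cis relation of the C3 and C6 arms is fixed by the bicycle, and on that one point it is more secure than an SN2 closure. Against it: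
- A1 is achiral and carries no aryl ring, so it must be desymmetrised.
- The C1–C7 bond must be cleaved again, and a Baeyer–Villiger insertion has no clear preference between C2 and C7 once symmetry is broken only at remote C5.
- C7 then emerges oxygenated and must be turned into an arylmethyl group, and C1 emerges as a carboxyl derivative that must become an aryl ketone.
- Reagents add to the alkene of A1 from the exo face, which puts the C5 oxygen trans to the two arms and calls for an inversion.

The chosen route gives up the built-in cis guarantee but takes absolute configuration from 1, introduces both aryl groups directly at their final oxidation levels, and needs far fewer operations after ring formation.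

**Alternative 2:** The disconnection cuts C3–C4 and C5–C6, with the C5 hydroxyl replaced by an acetyl group and the C1 ketone by a protected primary alcohol. In the forward key step SnCl4 ionises the 4-methyl-4-vinyl-1,3-dioxolane A5 to an oxocarbenium ion at C3, the vinyl terminus C4 adds to it, and the resulting cation at C5 is quenched by a pinacol shift of C6, giving the all-cis 3-acetyloxolane A4. In its favour, two C–C bonds, the ring and the all-cis relation of three centres arise in one stereocontrolled step; on relative stereocontrol it is stronger than the chosen route. Against it: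
- Acetyl must become hydroxyl by Baeyer–Villiger oxidation and ester cleavage, with a peracid acting beside an electron-rich arene.
- The silyloxyethyl arm of A4 must become an aryl ketone by desilylation, oxidation, aryl addition and a second oxidation.
- The electron-rich arylmethyl group on C6 sits close to the oxocarbenium oxygen and can capture the cation by oxa-Pictet–Spengler cyclisation in competition with the vinyl group.
- A5 holds a fully substituted allylic ether carbon next to the C6 stereocentre and needs an enantioselective synthesis of its own.

The chosen route offers both aryl units at their final oxidation level directly after the key step and two steps to the target from there.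

**Alternative 3:** The disconnection cuts O–C3 and C5–C6, with C5 as a malonate carbon. In the forward key step the racemic donor–acceptor cyclopropane A7 and the arylacetaldehyde A8 combine under MgI2 with a chiral pybox ligand: the aldehyde oxygen opens the cyclopropane at the donor carbon C3 with inversion and the malonate carbon C5 closes onto the aldehyde carbon C6, giving the 2,5-cis oxolane diester A6. In its favour it is the most convergent plan, it sets absolute configuration catalytically from racemic material, and it reaches the ring in fewer steps without the loss of half the material in a resolution; on those points it is stronger than the chosen route. Against it: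
- C5 of A6 is a quaternary diester carbon; both ester carbons must be excised and replaced by a hydroxyl cis to its neighbours, a multi-step exchange whose stereochemistry the key step does not control.
- The styryl C1=C2 bond of A6 must be oxidised regioselectively to the C1 ketone, and an alkene between an aryl ring and an allylic ether has no reliable bias.
- A8 is an enolisable, self-condensing aldehyde, a poor partner for a Lewis-acid annulation, and the alkenyl donor of A7 activates the cyclopropane less than an aryl donor.

The chosen route offers the C5 oxygen and the C1 carbonyl already in place at the price of a chiral-pool sequence and one resolution.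

Key step: step 13

Assumption: the (R,R)-(salen)Co(OAc) complex is taken to be the enantiomer that hydrates (S)-configured 2-alkyloxiranes and spares the (R)-epimer; if the sense of this catalyst family is the reverse, the (S,S)-complex is used in step 10 and nothing else changes.

## Route

Step 1
Reactants: 1 2-deoxy-L-ribose
Product: 2 (2S,3R)-hex-5-ene-1,2,3-triol
Conditions: Ph3PCH3Br (3.5 equiv), KOtBu (3.4 equiv), THF, 0 °C → reflux
Reagents that add atoms: methyltriphenylphosphonium bromide, used as its ylide, C[P+](c1ccccc1)(c1ccccc1)c1ccccc1.[Br-]
Why: Wittig methylenation of the open-chain aldehyde in equilibrium with the lactol; excess ylide covers the acidic hydroxyls, and neither carbinol centre is touched, so sugar C3 and C4 become C5 and C6 of the chain unchanged.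

Step 2
Reactants: 2 (2S,3R)-hex-5-ene-1,2,3-triol
Product: 3 (1R)-1-[(4S)-2,2-dimethyl-1,3-dioxolan-4-yl]but-3-en-1-ol
Conditions: Me2C(OMe)2, TsOH·H2O (cat.), acetone, rt
Reagents that add atoms: 2,2-dimethoxypropane, COC(C)(C)OC
Why: Acid-catalysed acetonide formation under equilibrating conditions should settle on the terminal 1,2-diol, because the internal dioxolane of this erythro diol would be cis-4,5-disubstituted and the 1,3-dioxane would carry an axial methyl; only the future C5 hydroxyl stays free.

Step 3
Reactants: 3 (1R)-1-[(4S)-2,2-dimethyl-1,3-dioxolan-4-yl]but-3-en-1-ol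
Product: 4 (4S)-4-[(1R)-1-(benzyloxy)but-3-en-1-yl]-2,2-dimethyl-1,3-dioxolane
Conditions: NaH, BnBr, Bu4NI (cat.), THF/DMF, 0 °C → rt
Reagents that add atoms: benzyl bromide, BrCc1ccccc1
Why: Williamson etherification of the single free secondary alcohol; benzyl is chosen because it cannot migrate to a neighbouring alkoxide in the later ring closure and is removed in the final hydrogenolysis.

Step 4
Reactants: 4 (4S)-4-[(1R)-1-(benzyloxy)but-3-en-1-yl]-2,2-dimethyl-1,3-dioxolane
Product: 5 (2S,3R)-3-(benzyloxy)hex-5-ene-1,2-diol
Conditions: AcOH/H2O (4:1), 45 °C
Reagents that add atoms: none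
Why: Acid hydrolysis of the isopropylidene acetal; the benzyl ether and the alkene are inert to aqueous acetic acid and no stereocentre is involved.

Step 5
Reactants: 5 (2S,3R)-3-(benzyloxy)hex-5-ene-1,2-diol
Product: 7 (2S)-2-[(1R)-1-(benzyloxy)but-3-en-1-yl]oxirane, via primary tosylate 6 (not isolated)
Conditions: NaH (2.2 equiv), 1-tosylimidazole (1.05 equiv), THF, 0 °C → rt
Reagents that add atoms: none
Why: One-flask diol-to-epoxide conversion: the less hindered primary alkoxide is sulfonylated first and the neighbouring secondary alkoxide then displaces the tosylate in a 3-exo-tet Williamson closure. The C–O bond at the secondary carbon (future C6) is not broken, so its configuration is retained, and with the C5 oxygen already benzylated no Payne rearrangement is possible.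

Step 6
Reactants: 8 4-bromo-2-methoxyphenol
Product: 9 1-(benzyloxy)-4-bromo-2-methoxybenzene
Conditions: BnBr, K2CO3, DMF, rt
Reagents that add atoms: benzyl bromide, BrCc1ccccc1
Why: Williamson O-alkylation of the phenoxide; the aryl bromide is untouched.

Step 7
Reactants: 7 (2S)-2-[(1R)-1-(benzyloxy)but-3-en-1-yl]oxirane; 9 1-(benzyloxy)-4-bromo-2-methoxybenzene
Product: 11 (2S,3R)-3-(benzyloxy)-1-[4-(benzyloxy)-3-methoxyphenyl]hex-5-en-2-ol, via arylmagnesium bromide 10 (not isolated)
Conditions: 9, Mg, THF, reflux; then CuI (10 mol %), 7, THF, −30 → 0 °C; aq. NH4Cl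
Reagents that add atoms: none
Why: Copper-catalysed Grignard opening of a monosubstituted epoxide: the aryl copper species attacks the unsubstituted carbon (C7), forming the aryl–C7 bond and leaving the C6 hydroxyl with unchanged configuration; the terminal alkene and the benzyl ethers are inert.

Step 8
Reactants: 11 (2S,3R)-3-(benzyloxy)-1-[4-(benzyloxy)-3-methoxyphenyl]hex-5-en-2-ol
Product: 12 (2S,3R)-3-(benzyloxy)-1-[4-(benzyloxy)-3-methoxyphenyl]hex-5-en-2-yl 4-methylbenzenesulfonate
Conditions: TsCl, Et3N, DMAP (cat.), CH2Cl2, 0 °C → rt
Reagents that add atoms: 4-toluenesulfonyl chloride, Cc1ccc(S(=O)(=O)Cl)cc1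
Why: O-sulfonylation with retention turns the C6 oxygen into the leaving group for the ring closure and removes the only free hydroxyl before the alkene is oxidised, so the coming oxirane cannot be opened intramolecularly.

Step 9
Reactants: 12 (2S,3R)-3-(benzyloxy)-1-[4-(benzyloxy)-3-methoxyphenyl]hex-5-en-2-yl 4-methylbenzenesulfonate
Product: 13 (2S,3R)-3-(benzyloxy)-1-[4-(benzyloxy)-3-methoxyphenyl]-4-(oxiran-2-yl)butan-2-yl 4-methylbenzenesulfonate, both epimers at the oxirane carbon
Conditions: mCPBA, CH2Cl2, 0 °C → rt
Reagents that add atoms: 3-chloroperbenzoic acid, O=C(OO)c1cccc(Cl)c1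
Why: Prilezhaev epoxidation of the terminal alkene; the remote C5 centre is not expected to bias the two faces, so both epimers should form in comparable amounts, and the sulfonate, the benzyl ethers and the dialkoxyarene should survive the peracid at this temperature.

Step 10
Reactants: 13 (2S,3R)-3-(benzyloxy)-1-[4-(benzyloxy)-3-methoxyphenyl]-4-(oxiran-2-yl)butan-2-yl 4-methylbenzenesulfonate, both epimers
Product: 14 (2S,3R)-3-(benzyloxy)-1-[4-(benzyloxy)-3-methoxyphenyl]-4-[(2R)-oxiran-2-yl]butan-2-yl 4-methylbenzenesulfonate
Conditions: (R,R)-(salen)Co(OAc) (2 mol %; salen = N,N'-bis(3,5-di-tert-butylsalicylidene)cyclohexane-1,2-diaminate), H2O (0.55 equiv), THF, 0 °C → rt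
Reagents that add atoms: none
Why: Jacobsen hydrolytic kinetic resolution: the chiral complex of trivalent cobalt hydrates the (S)-oxirane epimer much faster than the (R)-epimer, so the C3 configuration of recovered 14 is set by the catalyst and not by the substrate; the polar diol from the unwanted epimer is removed by chromatography.

Step 11
Reactants: 15 vanillin
Product: 16 4-(benzyloxy)-3-methoxybenzaldehyde
Conditions: BnBr, K2CO3, DMF, rt
Reagents that add atoms: benzyl bromide, BrCc1ccccc1
Why: Williamson O-alkylation of the phenoxide; the aldehyde is untouched.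

Step 12
Reactants: 16 4-(benzyloxy)-3-methoxybenzaldehyde; 17 propane-1,3-dithiol
Product: 18 2-[4-(benzyloxy)-3-methoxyphenyl]-1,3-dithiane
Conditions: BF3·OEt2 (0.2 equiv), CH2Cl2, 0 °C → rt
Reagents that add atoms: none
Why: Lewis-acid-catalysed dithioacetalisation of the aryl aldehyde (first stage of the Corey–Seebach umpolung); at low catalyst loading and short contact the aryl benzyl ether should be left intact.

Step 13
Reactants: 18 2-[4-(benzyloxy)-3-methoxyphenyl]-1,3-dithiane; 14 (2S,3R)-3-(benzyloxy)-1-[4-(benzyloxy)-3-methoxyphenyl]-4-[(2R)-oxiran-2-yl]butan-2-yl 4-methylbenzenesulfonate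
Product: 21 2-{[(2R,4R,5R)-4-(benzyloxy)-5-[4-(benzyloxy)-3-methoxybenzyl]oxolan-2-yl]methyl}-2-[4-(benzyloxy)-3-methoxyphenyl]-1,3-dithiane, via 2-lithiodithiane 19 (not isolated), via lithium alkoxide 20 (not isolated)
Conditions: 18 (1.3 equiv), n-BuLi (1.2 equiv), THF, −30 °C; then 14, DMPU, −78 °C → rt (40 °C if closure is slow)
Reagents that add atoms: none
Why: n-BuLi removes the acidic C–H between the two sulfur atoms of 18, and the resulting carbanion 19, an aryl acyl-anion equivalent, opens the oxirane of 14 by SN2 attack at its unsubstituted carbon (C2), which forms C1–C2 and releases lithium alkoxide 20 on C3 without touching that centre. Alkoxide 20 then displaces the C6 tosylate from the rear in an intramolecular Williamson etherification, which forms O–C6. The closest known reaction type is the opening of terminal epoxides by 2-lithio-1,3-dithianes with in-flask cyclisation of the liberated alkoxide onto a sulfonate, and the oxolane (O, C3, C4, C5, C6) closes in the 5-exo-tet mode. The one centre set in this step is C6, which goes from S in 14 to R in 21; it is controlled by the stereospecific inversion of the SN2 displacement acting on the sugar-derived configuration of the tosylate carbon, while C3 and C5 are carried through unchanged. The step needs attack at the oxirane terminus and not at C3, which the monosubstituted oxirane secures, and it needs the carbanion to prefer the oxirane over the tosylate, which the hindered, β-oxygenated secondary position of the sulfonate and the low addition temperature should secure. Only one ring can form because the C5 oxygen is capped as a non-migrating benzyl ether, so the alkoxide has no exchange partner and no other ring size is within reach. DMPU loosens the lithium ion pairs so that opening and closure proceed at or below room temperature, which limits base-induced elimination of the homobenzylic tosylate.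

Step 14
Reactants: 21 2-{[(2R,4R,5R)-4-(benzyloxy)-5-[4-(benzyloxy)-3-methoxybenzyl]oxolan-2-yl]methyl}-2-[4-(benzyloxy)-3-methoxyphenyl]-1,3-dithiane
Product: 22 1-[4-(benzyloxy)-3-methoxyphenyl]-2-[(2R,4R,5R)-4-(benzyloxy)-5-[4-(benzyloxy)-3-methoxybenzyl]oxolan-2-yl]ethan-1-one
Conditions: MeI, CaCO3, MeCN/H2O (9:1), 45 °C
Reagents that add atoms: water, O
Why: Alkylative hydrolysis of the dithioketal: S-methylation gives a sulfonium ion that ionises to an aryl-stabilised thionium ion, which water captures; CaCO3 neutralises the HI so that the β-alkoxy ketone is not exposed to acid or base and C3 is not put at risk, and no halogenating oxidant touches the electron-rich rings.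

Step 15
Reactants: 22 1-[4-(benzyloxy)-3-methoxyphenyl]-2-[(2R,4R,5R)-4-(benzyloxy)-5-[4-(benzyloxy)-3-methoxybenzyl]oxolan-2-yl]ethan-1-one
Product: 23 renealtin A, 1-(4-hydroxy-3-methoxyphenyl)-2-[(2R,4R,5R)-4-hydroxy-5-(4-hydroxy-3-methoxybenzyl)oxolan-2-yl]ethan-1-one
Conditions: H2 (1 atm), Pd/C (10 wt %), EtOAc, rt
Reagents that add atoms: none
Why: Catalytic hydrogenolysis cleaves the two aryl benzyl ethers and the alkyl benzyl ether under neutral conditions that cannot trigger retro-oxa-Michael opening; the electron-rich aryl ketone should be reduced only slowly at atmospheric pressure in an aprotic solvent.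

## Compound list

1 | 2-deoxy-L-ribose, (3R,4S)-3,4,5-trihydroxypentanal (handled as its lactol forms) | O=CC[C@@H](O)[C@@H](O)CO | starting material
2 | (2S,3R)-hex-5-ene-1,2,3-triol | C=CC[C@@H](O)[C@@H](O)CO | intermediate
3 | (1R)-1-[(4S)-2,2-dimethyl-1,3-dioxolan-4-yl]but-3-en-1-ol | C=CC[C@@H](O)[C@@H]1COC(C)(C)O1 | intermediate
4 | (4S)-4-[(1R)-1-(benzyloxy)but-3-en-1-yl]-2,2-dimethyl-1,3-dioxolane | C=CC[C@@H](OCc1ccccc1)[C@@H]1COC(C)(C)O1 | intermediate
5 | (2S,3R)-3-(benzyloxy)hex-5-ene-1,2-diol | C=CC[C@@H](OCc1ccccc1)[C@@H](O)CO | intermediate
6 | (2S,3R)-3-(benzyloxy)-2-hydroxyhex-5-en-1-yl 4-methylbenzenesulfonate (present as its sodium alkoxide) | C=CC[C@@H](OCc1ccccc1)[C@@H](O)COS(=O)(=O)c1ccc(C)cc1 | intermediate (not isolated)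
7 | (2S)-2-[(1R)-1-(benzyloxy)but-3-en-1-yl]oxirane | C=CC[C@@H](OCc1ccccc1)[C@@H]1CO1 | intermediate
8 | 4-bromo-2-methoxyphenol | COc1cc(Br)ccc1O | starting material
9 | 1-(benzyloxy)-4-bromo-2-methoxybenzene | COc1cc(Br)ccc1OCc1ccccc1 | intermediate
10 | [4-(benzyloxy)-3-methoxyphenyl]magnesium bromide | COc1cc([Mg]Br)ccc1OCc1ccccc1 | intermediate (not isolated)
11 | (2S,3R)-3-(benzyloxy)-1-[4-(benzyloxy)-3-methoxyphenyl]hex-5-en-2-ol | C=CC[C@@H](OCc1ccccc1)[C@@H](O)Cc1ccc(OCc2ccccc2)c(OC)c1 | intermediate
12 | (2S,3R)-3-(benzyloxy)-1-[4-(benzyloxy)-3-methoxyphenyl]hex-5-en-2-yl 4-methylbenzenesulfonate | C=CC[C@@H](OCc1ccccc1)[C@@H](OS(=O)(=O)c1ccc(C)cc1)Cc1ccc(OCc2ccccc2)c(OC)c1 | intermediate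
13 | (2S,3R)-3-(benzyloxy)-1-[4-(benzyloxy)-3-methoxyphenyl]-4-(oxiran-2-yl)butan-2-yl 4-methylbenzenesulfonate, both epimers at the oxirane carbon | COc1cc(C[C@H](OS(=O)(=O)c2ccc(C)cc2)[C@H](OCc2ccccc2)CC2CO2)ccc1OCc1ccccc1 | intermediate
14 | (2S,3R)-3-(benzyloxy)-1-[4-(benzyloxy)-3-methoxyphenyl]-4-[(2R)-oxiran-2-yl]butan-2-yl 4-methylbenzenesulfonate | COc1cc(C[C@H](OS(=O)(=O)c2ccc(C)cc2)[C@H](OCc2ccccc2)C[C@@H]2CO2)ccc1OCc1ccccc1 | intermediate
15 | vanillin, 4-hydroxy-3-methoxybenzaldehyde | COc1cc(C=O)ccc1O | starting material
16 | 4-(benzyloxy)-3-methoxybenzaldehyde | COc1cc(C=O)ccc1OCc1ccccc1 | intermediate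
17 | propane-1,3-dithiol | SCCCS | starting material
18 | 2-[4-(benzyloxy)-3-methoxyphenyl]-1,3-dithiane | COc1cc(C2SCCCS2)ccc1OCc1ccccc1 | intermediate
19 | {2-[4-(benzyloxy)-3-methoxyphenyl]-1,3-dithian-2-yl}lithium | COc1cc(C2([Li])SCCCS2)ccc1OCc1ccccc1 | intermediate (not isolated)
20 | lithium (2R,4R,5S)-4-(benzyloxy)-6-[4-(benzyloxy)-3-methoxyphenyl]-1-{2-[4-(benzyloxy)-3-methoxyphenyl]-1,3-dithian-2-yl}-5-(tosyloxy)hexan-2-olate | COc1cc(C[C@H](OS(=O)(=O)c2ccc(C)cc2)[C@H](OCc2ccccc2)C[C@@H](O[Li])CC2(c3ccc(OCc4ccccc4)c(OC)c3)SCCCS2)ccc1OCc1ccccc1 | intermediate (not isolated)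
21 | 2-{[(2R,4R,5R)-4-(benzyloxy)-5-[4-(benzyloxy)-3-methoxybenzyl]oxolan-2-yl]methyl}-2-[4-(benzyloxy)-3-methoxyphenyl]-1,3-dithiane | COc1cc(C[C@H]2O[C@@H](CC3(c4ccc(OCc5ccccc5)c(OC)c4)SCCCS3)C[C@H]2OCc2ccccc2)ccc1OCc1ccccc1 | intermediate
22 | 1-[4-(benzyloxy)-3-methoxyphenyl]-2-[(2R,4R,5R)-4-(benzyloxy)-5-[4-(benzyloxy)-3-methoxybenzyl]oxolan-2-yl]ethan-1-one | COc1cc(C[C@H]2O[C@@H](CC(=O)c3ccc(OCc4ccccc4)c(OC)c3)C[C@H]2OCc2ccccc2)ccc1OCc1ccccc1 | intermediate
23 | renealtin A, 1-(4-hydroxy-3-methoxyphenyl)-2-[(2R,4R,5R)-4-hydroxy-5-(4-hydroxy-3-methoxybenzyl)oxolan-2-yl]ethan-1-one | COc1cc(C[C@H]2O[C@@H](CC(=O)c3ccc(O)c(OC)c3)C[C@H]2O)ccc1O | target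

## Step count and least certain steps

Total step count: 15. Longest linear sequence: 12 steps, from 1 through steps 1–5, 7–10 and 13–15. Compounds 9 and 16 are also catalogue items; buying them would remove steps 6 and 11 without changing the linear sequence.

**Step 13 (key step).** The most likely failure is loss of chemoselectivity. Carbanion 19 is aryl-stabilised and hindered and opens oxiranes more slowly than simple dithiane anions, so removal of a benzylic C7 proton with E2 loss of the C6 tosylate, or attack at the sulfonyl sulfur, may compete. A second possibility is sluggish closure of alkoxide 20 at the β-oxygenated secondary carbon; on prolonged warming, aryl-assisted ionisation of the homobenzylic tosylate would erode the inversion at C6. The fallback moves the aryl–C1 bond formation to a later stage. Oxirane 14 is treated with the smaller, more nucleophilic 2-lithio-1,3-dithiane (1,3-dithiane, n-BuLi, THF, −78 °C → rt), which by the same opening and closure should give the 2-(oxolan-2-ylmethyl)-1,3-dithiane F1. Hydrolysis (MeI, CaCO3, aqueous MeCN) gives the oxolan-2-ylacetaldehyde F2, addition of Grignard reagent 10 at −78 °C gives the secondary carbinol F3 as a mixture of C1 epimers, and Dess–Martin oxidation returns to the route at 22.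

**Step 10.** The hydration may be slow or poorly selective if the wanted sense is the mismatched pairing of catalyst with the C5/C6 centres, or if the bulky, non-volatile substrate binds weakly; half of the material is lost in any case. The fallback resolves in the opposite sense and rebuilds the oxirane. Mixture 13 is treated with the (S,S)-complex so that the (R)-epimer is the one hydrated, giving the (5R)-diol F4. Selective sulfonylation of its primary hydroxyl (TsCl, Bu2SnO cat., Et3N) gives the hydroxy bis-tosylate F5, and K2CO3 in MeOH at 0 °C closes the oxirane by 3-exo displacement of the primary sulfonate with the C3–O bond untouched, returning to the route at 14.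

**Step 14.** S-methylation of the congested ketone thioketal may stall, and if acid builds up the freed β-alkoxy ketone can lose the ring oxygen by β-elimination and re-close with scrambling at C3. The fallback activates by oxidation instead of alkylation: 21 is oxidised at one sulfur with NaIO4 (1 equiv, MeOH/H2O, 0 °C) to the dithiane mono-S-oxide F6, which is hydrolysed with a trace of TsOH in wet acetone at 0 °C, returning to the route at 22.

**Step 15.** The aryl ketone may be over-reduced to the benzylic alcohol or methylene while the slower alkyl benzyl ether at C5 is still being cleaved, and traces of sulfur from step 14 can stall the catalyst. The fallback is non-reductive debenzylation of 22 with BCl3 and pentamethylbenzene as cation scavenger in CH2Cl2 at −78 → −30 °C, which leads directly to 23. No new compound arises on this path, which is recorded as F0.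

**Step 2.** Acetonide formation may give a mixture of regioisomers, which would place the benzyl group on the wrong oxygen in step 3. The fallback differentiates the hydroxyls by sulfonylation. Triol 2 is tosylated at the primary hydroxyl (TsCl, Bu2SnO cat., Et3N, CH2Cl2) to the triol monotosylate F7. This is closed with K2CO3 in MeOH at 0 °C to the epoxy alcohol F8, and the reaction is stopped as soon as F7 is consumed so that Payne equilibration does not set in. Benzylation under non-basic conditions (BnBr, Ag2O, CH2Cl2), chosen so that no epoxy alkoxide is formed, returns to the route at 7.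

## Further compounds

F1 | step 13 | 2-{[(2R,4R,5R)-4-(benzyloxy)-5-[4-(benzyloxy)-3-methoxybenzyl]oxolan-2-yl]methyl}-1,3-dithiane | COc1cc(C[C@H]2O[C@@H](CC3SCCCS3)C[C@H]2OCc2ccccc2)ccc1OCc1ccccc1
F2 | step 13 | 2-[(2R,4R,5R)-4-(benzyloxy)-5-[4-(benzyloxy)-3-methoxybenzyl]oxolan-2-yl]acetaldehyde | COc1cc(C[C@H]2O[C@@H](CC=O)C[C@H]2OCc2ccccc2)ccc1OCc1ccccc1
F3 | step 13 | 1-[4-(benzyloxy)-3-methoxyphenyl]-2-[all-cis-4-(benzyloxy)-5-[4-(benzyloxy)-3-methoxybenzyl]oxolan-2-yl]ethan-1-ol, ring configured as in 22, both C1 epimers | COc1cc(C[C@H]2O[C@@H](CC(O)c3ccc(OCc4ccccc4)c(OC)c3)C[C@H]2OCc2ccccc2)ccc1OCc1ccccc1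
F4 | step 10 | (2S,3R,5R)-3-(benzyloxy)-1-[4-(benzyloxy)-3-methoxyphenyl]-5,6-dihydroxyhexan-2-yl 4-methylbenzenesulfonate | COc1cc(C[C@H](OS(=O)(=O)c2ccc(C)cc2)[C@H](OCc2ccccc2)C[C@@H](O)CO)ccc1OCc1ccccc1
F5 | step 10 | (2R,4R,5S)-4-(benzyloxy)-6-[4-(benzyloxy)-3-methoxyphenyl]-2-hydroxyhexane-1,5-diyl bis(4-methylbenzenesulfonate) | COc1cc(C[C@H](OS(=O)(=O)c2ccc(C)cc2)[C@H](OCc2ccccc2)C[C@@H](O)COS(=O)(=O)c2ccc(C)cc2)ccc1OCc1ccccc1
F6 | step 14 | 1-oxide of dithiane 21 (mono-S-oxide, sulfoxide isomers not separated) | COc1cc(C[C@H]2O[C@@H](CC3(c4ccc(OCc5ccccc5)c(OC)c4)SCCCS3=O)C[C@H]2OCc2ccccc2)ccc1OCc1ccccc1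
F0 | step 15 | none | none
F7 | step 2 | (2S,3R)-2,3-dihydroxyhex-5-en-1-yl 4-methylbenzenesulfonate | C=CC[C@@H](O)[C@@H](O)COS(=O)(=O)c1ccc(C)cc1
F8 | step 2 | (1R)-1-[(2S)-oxiran-2-yl]but-3-en-1-ol | C=CC[C@@H](O)[C@@H]1CO1
A1 | alternative 1 | meso 8-oxabicyclo[3.2.1]oct-6-en-3-one | O=C1C[C@@H]2C=C[C@H](C1)O2
A2 | alternative 1 | furan | c1ccoc1
A3 | alternative 1 | 1,1,3,3-tetrabromoacetone | O=C(C(Br)Br)C(Br)Br
A4 | alternative 2 | 1-[all-cis-2-(4-benzyloxy-3-methoxybenzyl)-5-{2-[(tert-butyldiphenylsilyl)oxy]ethyl}oxolan-3-yl]ethan-1-one | COc1cc(C[C@H]2O[C@@H](CCO[Si](c3ccccc3)(c3ccccc3)C(C)(C)C)C[C@H]2C(C)=O)ccc1OCc1ccccc1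
A5 | alternative 2 | (5R)-5-(4-benzyloxy-3-methoxybenzyl)-2-{2-[(tert-butyldiphenylsilyl)oxy]ethyl}-4-methyl-4-vinyl-1,3-dioxolane, configuration at C2 and C4 left open | COc1cc(C[C@H]2OC(CCO[Si](c3ccccc3)(c3ccccc3)C(C)(C)C)OC2(C)C=C)ccc1OCc1ccccc1
A6 | alternative 3 | dimethyl cis-2-(4-benzyloxy-3-methoxybenzyl)-5-[(E)-2-(4-benzyloxy-3-methoxyphenyl)ethenyl]oxolane-3,3-dicarboxylate | COc1cc(C[C@H]2O[C@@H](/C=C/c3ccc(OCc4ccccc4)c(OC)c3)CC2(C(=O)OC)C(=O)OC)ccc1OCc1ccccc1
A7 | alternative 3 | racemic dimethyl 2-[(E)-2-(4-benzyloxy-3-methoxyphenyl)ethenyl]cyclopropane-1,1-dicarboxylate | COC(=O)C1(C(=O)OC)CC1/C=C/c1ccc(OCc2ccccc2)c(OC)c1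
A8 | alternative 3 | 2-(4-benzyloxy-3-methoxyphenyl)acetaldehyde | COc1cc(CC=O)ccc1OCc1ccccc1
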